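Time on its own told me little at this bench, so when I handed over theta and eta, both to be read at 80 min, I counted it in substrate lifetimes.

all flasks: gas 200 mM (held)

|  | substrate | temperature | remark | time |
|---|---|---|---|---|
| grey | 1.1 M | 78 °C | run made earlier |  |
| blue | 1.8 M | 94 °C | run made earlier |  |
| theta | 0.80 M | 80 °C |  | 80 min |
| eta | 0.80 M | 90 °C |  | 80 min |

| run | time / min | intermediate D / % | target / % | intermediate A / % | intermediate B / % | side product / % | substrate / % |
|---|---|---|---|---|---|---|---|
| grey | 4.00 | 1 | 1 | 11 | 0 | 0 | 88 |
| grey | 12.0 | 0 | 3 | 32 | 0 | 1 | 70 |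
| grey | 20.0 | 4 | 1 | 42 | 1 | 0 | 53 |
| grey | 30.0 | 0 | 0 | 58 | 1 | 2 | 43 |
| grey | 50.0 | 1 | 0 | 75 | 0 | 0 | 20 |
| blue | 2.00 | 2 | 1 | 29 | 1 | 0 | 69 |
| blue | 6.00 | 1 | 0 | 60 | 1 | 1 | 36 |
| blue | 10.0 | 0 | 0 | 80 | 2 | 1 | 19 |
| blue | 15.0 | 0 | 1 | 90 | 3 | 0 | 10 |
| blue | 25.0 | 0 | 1 | 98 | 3 | 2 | 3 |

(scatter of a reading: 1.5 percentage points)

- at the start none of the gas is in solution

- which of these there is most of at the end, counted by the substrate in it, theta (intermediate A / side product / substrate / intermediate B / intermediate D)
- which of these there is most of at the end, counted by the substrate in it, eta (intermediate A / side product / substrate / intermediate B / intermediate D)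
- how much there is at the end of the one of these that leads, in percent of the substrate charged: theta
- how much there is at the end of the one of these that leads, in percent of the substrate charged: eta

My note for whoever took over ran like this. Each flask started with substrate, which turned into intermediate A, and in the earlier runs no other species read above 4%. I took a first-order rate constant k for substrate loss from one reading per run: 0.0322 /min in grey, with 20% left at 50.0 min, and 0.166 /min in blue, with 19% left at 10.0 min. I assumed that k ignored the charge and interpolated ln k in temperature, which gave 0.0395 /min for theta and 0.110 /min for eta.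

I then counted turnovers N, k times the time: 3.16 for theta and 8.82 for eta. N is the number of substrate lifetimes in the run, and the substrate left is exp(−N). So I expected 4.24% of the substrate in theta and 0.0148% in eta. That left room of 95.8% in theta for intermediate A and whatever it feeds. Theta, I wrote, would still hold more substrate than eta at that time.

The forecast named intermediate A for theta at 92% and intermediate A for eta at 88%, saying “Intermediate A takes nearly everything else”. Its theta figure stood below my room.

    substrate → intermediate A (k = 0.0362 /min, Ea = 119 kJ/mol)
    reagent + intermediate A → intermediate B (k = 0.00302 /M/min, Ea = 96.0 kJ/mol)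
    reagent + intermediate B ⇌ intermediate C (K = 15.2 /M, k = 0.00562 /M/min, Ea = 84.0 kJ/mol, ΔH = −28.0 kJ/mol)
    intermediate B → intermediate D (k = 0.0261 /min, Ea = 114 kJ/mol)
    intermediate D → side product (k = 0.00560 /min, Ea = 114 kJ/mol)
    reagent + intermediate D → target (k = 0.00172 /M/min, Ea = 91.0 kJ/mol)
    gas ⇌ reagent, rate k7*(csat - [reagent]) (kL = 0.312 /min)
    2 reagent → homo dimer (k = 0.0485 /M/min, Ea = 69.0 kJ/mol)
    (constants at 80 °C)

Theta ended with 91.5% of intermediate A and eta with 91.1%, and intermediate A led in both. Eta had stood at 94.9% of intermediate A at 40.0 min. Theta's substrate ended at 5.52% against my 4.24%. Read at 30 min, the same flask counted 1.19 turnovers, which gave 30.6% left, and that neighbour held 33.8% of its substrate.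

(The numbers in the tables are calculated for an exercise; scatter was added.)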